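**Plan**

Ring A is numbered C1(=O), C2(OH), C3(CH3), C4(=O), C5 (bond to ring B) and C6 (2-methoxyphenethyl chain). Ring B carries primes in the same sense, with the phenethyl chain on C6'.
Feature: the para oxygens on C1 and C4 enclose the C6–C5 edge just as the 2-oxy group and the ring oxygen of a 2-siloxyfuran enclose its C3–C4 edge. The remaining C2–C3 edge, with its methyl group, is a butyne unit whose acyl activator can later be exchanged for the C2 oxygen.
Retrosynthesis: both quinones are unmasked last from methyl ethers. Ring A is cut at C1–C2 and C4–C3 into a 3,4-disubstituted 2-siloxyfuran and pent-3-yn-2-one. The parent butenolide is cut at its C3=C4 double bond (phosphonate olefination) and at its ester C–O bond, and the C5–C5' bond is cut into an aryllithium and a chloroacetyl Weinreb amide.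
Forward: the ring B arene is built first. The butenolide ring is then closed on it, ring A is closed by cycloaddition, and both six-membered rings are oxidised together.
Stereochemistry: the target has no stereocentre. The transient centres (phosphonate carbon, bridgeheads) are erased, and the hindered C5–C5' axis forms as a racemate.

Key step: step 12

Assumption: the target SMILES carries no stereodescriptor, so the C5–C5' axis is treated as unspecified and no atroposelective control is sought.
Abbreviation: ArB = 2,4,5-trimethoxy-3-methyl-6-(2-phenylethyl)phenyl, bonded through the carbon that becomes C5'.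

**Step 1**
Reactants: 1 3,5-dimethoxy-4-methylbenzaldehyde; 2 diethyl benzylphosphonate
Product: 3 (E)-1,3-dimethoxy-2-methyl-5-(2-phenylethenyl)benzene
Conditions: NaH, THF, 0 °C → rt
Reagents that add atoms: none
Why: Horner–Wadsworth–Emmons olefination of an unhindered, non-enolisable aromatic aldehyde by a benzylic phosphonate anion is a standard stilbene synthesis, and the E geometry it favours is of no consequence because the alkene is saturated in step 2.

**Step 2**
Reactants: 3 (E)-1,3-dimethoxy-2-methyl-5-(2-phenylethenyl)benzene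
Product: 4 1,3-dimethoxy-2-methyl-5-(2-phenylethyl)benzene
Conditions: H2 (1 atm), Pd/C, EtOAc, rt
Reagents that add atoms: none
Why: Catalytic hydrogenation over Pd/C at ambient pressure saturates the stilbene double bond only and leaves both arenes and the methyl ethers untouched.

**Step 3**
Reactants: 4 1,3-dimethoxy-2-methyl-5-(2-phenylethyl)benzene
Product: 5 1,5-dibromo-2,4-dimethoxy-3-methyl-6-(2-phenylethyl)benzene
Conditions: NBS (2.1 equiv), MeCN, 0 °C → rt, dark
Reagents that add atoms: N-bromosuccinimide, O=C1CCC(=O)N1Br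
Why: Electrophilic aromatic bromination in a polar solvent attacks only the two equivalent free positions, each ortho to one methoxy group and para to the other, while the unactivated phenyl ring and the benzylic positions stay inert in the absence of light.

**Step 4**
Reactants: 5 1,5-dibromo-2,4-dimethoxy-3-methyl-6-(2-phenylethyl)benzene
Product: 8 3-bromo-4,6-dimethoxy-5-methyl-2-(2-phenylethyl)phenol, via aryllithium 6 (not isolated), via dimethyl arylboronate 7 (not isolated)
Conditions: n-BuLi (1.0 equiv), THF, −78 °C; B(OMe)3, −78 °C → rt; 30% aq H2O2, 0 °C → rt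
Reagents that add atoms: hydrogen peroxide, OO (oxygen of 8); trimethyl borate, COB(OC)OC (boron and methoxy groups of 7 only); n-butyllithium, [Li]CCCC (lithium of 6 only)
Why: Lithium–bromine exchange with a single equivalent of n-BuLi converts one of the two equivalent C–Br bonds of the symmetric dibromide into a methoxy-chelated aryllithium, and the borylation–peroxide oxidation sequence (1,2-aryl shift from boron to oxygen) installs the C1' oxygen while the second bromine is kept for step 6.

**Step 5**
Reactants: 8 3-bromo-4,6-dimethoxy-5-methyl-2-(2-phenylethyl)phenol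
Product: 9 1-bromo-2,4,5-trimethoxy-3-methyl-6-(2-phenylethyl)benzene
Conditions: MeI, K2CO3, DMF, rt
Reagents that add atoms: iodomethane, CI
Why: Williamson ether synthesis on the phenoxide should proceed cleanly despite the two ortho substituents because iodomethane is a small SN2 electrophile, and the aryl bromide is inert.

**Step 6**
Reactants: 9 1-bromo-2,4,5-trimethoxy-3-methyl-6-(2-phenylethyl)benzene; 10 2-chloro-N-methoxy-N-methylacetamide
Product: 12 2-chloro-1-ArB-ethan-1-one, via aryllithium 11 (not isolated)
Conditions: n-BuLi, THF, −78 °C; then 10, −78 → 0 °C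
Reagents that add atoms: n-butyllithium, [Li]CCCC (lithium of 11 only)
Why: Lithium–bromine exchange followed by the Weinreb ketone synthesis forms the bond from C5' to the future C5 at the position fixed by the bromine, the chelated tetrahedral adduct preventing over-addition and the low temperature sparing the C–Cl bond, which avoids the ether cleavage that a Lewis acid acylation next to a methoxy group would risk.

**Step 7**
Reactants: 13 triethyl phosphonoacetate; 14 1-(2-bromoethyl)-2-methoxybenzene
Product: 15 ethyl 2-(diethoxyphosphoryl)-4-(2-methoxyphenyl)butanoate (racemic)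
Conditions: NaH, DMF, 0 → 60 °C
Reagents that add atoms: none
Why: SN2 alkylation of the stabilised sodium phosphonoacetate carbanion by a primary bromide is the usual entry to α-substituted phosphonoacetates, the modest basicity of the anion keeping elimination to the styrene in check, and the new centre is racemic and is erased in step 10.

**Step 8**
Reactants: 15 ethyl 2-(diethoxyphosphoryl)-4-(2-methoxyphenyl)butanoate
Product: 16 2-(diethoxyphosphoryl)-4-(2-methoxyphenyl)butanoic acid (racemic)
Conditions: 1 M aq NaOH, EtOH, rt; then 1 M HCl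
Reagents that add atoms: sodium hydroxide, [Na+].[OH-]
Why: Saponification with dilute hydroxide at room temperature is chemoselective because the carboxylic ethyl ester is attacked at its acyl carbon far faster than the phosphonate ethyl esters are cleaved.

**Step 9**
Reactants: 12 2-chloro-1-ArB-ethan-1-one; 16 2-(diethoxyphosphoryl)-4-(2-methoxyphenyl)butanoic acid
Product: 17 2-oxo-2-ArB-ethyl 2-(diethoxyphosphoryl)-4-(2-methoxyphenyl)butanoate (racemic)
Conditions: K2CO3, DMF, rt
Reagents that add atoms: none
Why: Carboxylate O-alkylation (SN2) profits from the high reactivity of the α-chloro ketone carbon, which lies one atom away from the crowded arene, and any premature olefination under the mild carbonate base only anticipates step 10.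

**Step 10**
Reactants: 17 2-oxo-2-ArB-ethyl 2-(diethoxyphosphoryl)-4-(2-methoxyphenyl)butanoate
Product: 18 3-[2-(2-methoxyphenyl)ethyl]-4-ArB-furan-2(5H)-one
Conditions: NaH, THF, 0 °C → rt
Reagents that add atoms: none
Why: In this intramolecular Horner–Wadsworth–Emmons reaction the phosphonate carbanion attacks the ketone in a 5-exo-trig closure and loss of diethyl phosphate sets the tetrasubstituted C3=C4 double bond, the established butenolide synthesis from acyloxymethyl ketones.

**Step 11**
Reactants: 18 3-[2-(2-methoxyphenyl)ethyl]-4-ArB-furan-2(5H)-one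
Product: 19 2-(tert-butyldimethylsiloxy)-3-[2-(2-methoxyphenyl)ethyl]-4-ArB-furan
Conditions: TBSOTf, Et3N, CH2Cl2, 0 °C
Reagents that add atoms: tert-butyldimethylsilyl trifluoromethanesulfonate, CC(C)(C)[Si](C)(C)OS(=O)(=O)C(F)(F)F
Why: In this soft enolisation, O-silylation of the lactone carbonyl acidifies the allylic, oxygen-flanked C5 protons so that Et3N removes one and the aromatic 2-siloxyfuran forms, which is the standard preparation of such dienes from 2(5H)-furanones.

**Step 12**
Reactants: 19 2-(tert-butyldimethylsiloxy)-3-[2-(2-methoxyphenyl)ethyl]-4-ArB-furan; 20 pent-3-yn-2-one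
Product: 22 1-{2-(tert-butyldimethylsiloxy)-5-hydroxy-3-[2-(2-methoxyphenyl)ethyl]-6-methyl-4-ArB-phenyl}ethan-1-one (ring A: C1 OTBS/C2 acetyl/C3 CH3/C4 OH/C5 ArB/C6 chain), via oxanorbornadiene 21 (not isolated)
Conditions: 20 (3 equiv), BHT (cat.), PhMe (1 M), 110 °C, sealed tube
Reagents that add atoms: none
Why: The siloxyfuran, a cyclic silyl ketene acetal diene, and the electron-poor ynone should combine in a normal-electron-demand [4+2] cycloaddition that is concerted but strongly asynchronous, the C4–C3 bond (furan C5 to the methyl-bearing alkyne carbon) running ahead of the C1–C2 bond (furan C2 to the acetyl-bearing carbon). The closest known reaction type is the Diels–Alder reaction of 2-trialkylsiloxyfurans with acetylenic ketones and esters, which delivers para-hydroquinone monosilyl ethers. Ring A closes as a six-membered carbocycle in this suprafacial [4+2] mode inside oxanorbornadiene 21, whose ketal-type C1–O bridge bond then ionises with the push of the siloxy oxygen, after which loss of the C4 hydrogen leaves the bridge oxygen as the C4 phenol and makes the sequence irreversible through aromatisation. No stereocentre survives, since both bridgehead centres of 21 are erased and the C5–C5' axis forms as a racemate. The step needs regioselectivity (methyl next to C4, acetyl next to C1), which the matched polarisation secures because the largest HOMO coefficient lies at the unsubstituted furan C5 and the largest LUMO coefficient at the ynone β-carbon. Shielding of the furan faces by the perpendicular ring B is met with excess dienophile, high concentration and heat, and it does not matter which oxygen finally holds the silyl group because step 13 methylates both.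

**Step 13**
Reactants: 22 ring A acetylhydroquinone monosilyl ether
Product: 24 1-{2,5-dimethoxy-3-[2-(2-methoxyphenyl)ethyl]-6-methyl-4-ArB-phenyl}ethan-1-one, via free hydroquinone 23 (not isolated)
Conditions: CsF, Cs2CO3, MeI, DMF, rt
Reagents that add atoms: iodomethane, CI
Why: Fluoride-induced cleavage of the aryl silyl ether and Williamson methylation of both phenoxides in one flask bring any silyl-migrated or desilylated material from step 12 to a single dimethyl ether, carbonate being too weak a base to C-methylate the ketone.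

**Step 14**
Reactants: 24 1-{2,5-dimethoxy-3-[2-(2-methoxyphenyl)ethyl]-6-methyl-4-ArB-phenyl}ethan-1-one
Product: 25 2,5-dimethoxy-3-[2-(2-methoxyphenyl)ethyl]-6-methyl-4-ArB-phenyl acetate
Conditions: mCPBA, CH2Cl2, 0 °C → rt
Reagents that add atoms: 3-chloroperoxybenzoic acid, OOC(=O)c1cccc(Cl)c1
Why: In this Baeyer–Villiger oxidation the electron-rich aryl group of the Criegee adduct, which bears an ortho methoxy donor, migrates far better than methyl, so that oxygen is inserted into the C2–acetyl bond and the aryl acetate forms.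

**Step 15**
Reactants: 25 2,5-dimethoxy-3-[2-(2-methoxyphenyl)ethyl]-6-methyl-4-ArB-phenyl acetate
Product: 26 2-acetoxy-3-methyl-6-[2-(2-methoxyphenyl)ethyl]-5-[4-methoxy-5-methyl-3,6-dioxo-2-(2-phenylethyl)cyclohexa-1,4-dien-1-yl]-1,4-benzoquinone
Conditions: (NH4)2Ce(NO3)6 (5 equiv), MeCN/H2O, 0 °C
Reagents that add atoms: water, O
Why: Oxidative demethylation of para-dimethoxyarenes by (NH4)2Ce(NO3)6 should act on the C1/C4 and C1'/C4' pairs of the two fully substituted rings, whereas the monomethoxy side-chain ring has a much higher oxidation potential and is spared, and partial loss of the acetate is harmless because step 16 removes it anyway.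

**Step 16**
Reactants: 26 acetoxyquinone–methoxyquinone
Product: 27 CNP0202346.0, 2-hydroxy-3-methyl-6-[2-(2-methoxyphenyl)ethyl]-5-[4-hydroxy-5-methyl-3,6-dioxo-2-(2-phenylethyl)cyclohexa-1,4-dien-1-yl]cyclohexa-2,5-diene-1,4-dione
Conditions: 1 M aq NaOH, THF, rt, argon; then 1 M HCl
Reagents that add atoms: sodium hydroxide, [Na+].[OH-]
Why: Hydroxide cleaves the C2 enol acetate by saponification and replaces the C2' methoxy group by addition–elimination at this vinylogous ester carbon, both quinones lack a free position for stray conjugate addition, the plain aryl methyl ether of the side chain is inert to aqueous base, and acidification frees the bis(hydroxyquinone).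

**Compound list**

1 | 3,5-dimethoxy-4-methylbenzaldehyde | COc1cc(C=O)cc(OC)c1C | starting material
2 | diethyl benzylphosphonate | CCOP(=O)(Cc1ccccc1)OCC | starting material
3 | (E)-1,3-dimethoxy-2-methyl-5-(2-phenylethenyl)benzene | COc1cc(/C=C/c2ccccc2)cc(OC)c1C | intermediate
4 | 1,3-dimethoxy-2-methyl-5-(2-phenylethyl)benzene | COc1cc(CCc2ccccc2)cc(OC)c1C | intermediate
5 | 1,5-dibromo-2,4-dimethoxy-3-methyl-6-(2-phenylethyl)benzene | COc1c(C)c(OC)c(Br)c(CCc2ccccc2)c1Br | intermediate
6 | [3-bromo-4,6-dimethoxy-5-methyl-2-(2-phenylethyl)phenyl]lithium (not isolated) | COc1c(C)c(OC)c(Br)c(CCc2ccccc2)c1[Li] | intermediate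
7 | dimethyl [3-bromo-4,6-dimethoxy-5-methyl-2-(2-phenylethyl)phenyl]boronate (not isolated) | COB(OC)c1c(OC)c(C)c(OC)c(Br)c1CCc1ccccc1 | intermediate
8 | 3-bromo-4,6-dimethoxy-5-methyl-2-(2-phenylethyl)phenol | COc1c(C)c(OC)c(Br)c(CCc2ccccc2)c1O | intermediate
9 | 1-bromo-2,4,5-trimethoxy-3-methyl-6-(2-phenylethyl)benzene | COc1c(C)c(OC)c(Br)c(CCc2ccccc2)c1OC | intermediate
10 | 2-chloro-N-methoxy-N-methylacetamide | CON(C)C(=O)CCl | starting material
11 | [2,4,5-trimethoxy-3-methyl-6-(2-phenylethyl)phenyl]lithium (not isolated) | COc1c(C)c(OC)c([Li])c(CCc2ccccc2)c1OC | intermediate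
12 | 2-chloro-1-[2,4,5-trimethoxy-3-methyl-6-(2-phenylethyl)phenyl]ethan-1-one | COc1c(C)c(OC)c(C(=O)CCl)c(CCc2ccccc2)c1OC | intermediate
13 | triethyl phosphonoacetate | CCOC(=O)CP(=O)(OCC)OCC | starting material
14 | 1-(2-bromoethyl)-2-methoxybenzene | COc1ccccc1CCBr | starting material
15 | ethyl 2-(diethoxyphosphoryl)-4-(2-methoxyphenyl)butanoate (racemic) | CCOC(=O)C(CCc1ccccc1OC)P(=O)(OCC)OCC | intermediate
16 | 2-(diethoxyphosphoryl)-4-(2-methoxyphenyl)butanoic acid (racemic) | CCOP(=O)(OCC)C(CCc1ccccc1OC)C(=O)O | intermediate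
17 | 2-oxo-2-[2,4,5-trimethoxy-3-methyl-6-(2-phenylethyl)phenyl]ethyl 2-(diethoxyphosphoryl)-4-(2-methoxyphenyl)butanoate (racemic) | CCOP(=O)(OCC)C(CCc1ccccc1OC)C(=O)OCC(=O)c1c(OC)c(C)c(OC)c(OC)c1CCc1ccccc1 | intermediate
18 | 3-[2-(2-methoxyphenyl)ethyl]-4-[2,4,5-trimethoxy-3-methyl-6-(2-phenylethyl)phenyl]furan-2(5H)-one | O=C1OCC(c2c(OC)c(C)c(OC)c(OC)c2CCc2ccccc2)=C1CCc1ccccc1OC | intermediate
19 | 2-(tert-butyldimethylsiloxy)-3-[2-(2-methoxyphenyl)ethyl]-4-[2,4,5-trimethoxy-3-methyl-6-(2-phenylethyl)phenyl]furan | CC(C)(C)[Si](C)(C)Oc1occ(-c2c(OC)c(C)c(OC)c(OC)c2CCc2ccccc2)c1CCc1ccccc1OC | intermediate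
20 | pent-3-yn-2-one | CC#CC(C)=O | starting material
21 | 2-acetyl-1-(tert-butyldimethylsiloxy)-3-methyl-6-[2-(2-methoxyphenyl)ethyl]-5-ArB-7-oxabicyclo[2.2.1]hepta-2,5-diene (racemic, not isolated) | CC(=O)C1=C(C)C2OC1(O[Si](C)(C)C(C)(C)C)C(CCc1ccccc1OC)=C2c1c(OC)c(C)c(OC)c(OC)c1CCc1ccccc1 | intermediate
22 | 1-{2-(tert-butyldimethylsiloxy)-5-hydroxy-3-[2-(2-methoxyphenyl)ethyl]-6-methyl-4-ArB-phenyl}ethan-1-one | CC(=O)c1c(C)c(O)c(-c2c(OC)c(C)c(OC)c(OC)c2CCc2ccccc2)c(CCc2ccccc2OC)c1O[Si](C)(C)C(C)(C)C | intermediate
23 | 1-{2,5-dihydroxy-3-[2-(2-methoxyphenyl)ethyl]-6-methyl-4-ArB-phenyl}ethan-1-one (not isolated) | CC(=O)c1c(C)c(O)c(-c2c(OC)c(C)c(OC)c(OC)c2CCc2ccccc2)c(CCc2ccccc2OC)c1O | intermediate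
24 | 1-{2,5-dimethoxy-3-[2-(2-methoxyphenyl)ethyl]-6-methyl-4-ArB-phenyl}ethan-1-one | CC(=O)c1c(C)c(OC)c(-c2c(OC)c(C)c(OC)c(OC)c2CCc2ccccc2)c(CCc2ccccc2OC)c1OC | intermediate
25 | 2,5-dimethoxy-3-[2-(2-methoxyphenyl)ethyl]-6-methyl-4-ArB-phenyl acetate | CC(=O)Oc1c(C)c(OC)c(-c2c(OC)c(C)c(OC)c(OC)c2CCc2ccccc2)c(CCc2ccccc2OC)c1OC | intermediate
26 | 2-acetoxy-3-methyl-6-[2-(2-methoxyphenyl)ethyl]-5-[4-methoxy-5-methyl-3,6-dioxo-2-(2-phenylethyl)cyclohexa-1,4-dien-1-yl]-1,4-benzoquinone | CC(=O)OC1=C(C)C(=O)C(C2=C(CCc3ccccc3)C(=O)C(OC)=C(C)C2=O)=C(CCc2ccccc2OC)C1=O | intermediate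
27 | CNP0202346.0 | COc1ccccc1CCC1=C(C2=C(CCc3ccccc3)C(=O)C(O)=C(C)C2=O)C(=O)C(C)=C(O)C1=O | target

**Step count**

- Total step count: 16.
- Longest linear sequence: 14 steps (steps 1–6 and 9–16, from 1). Steps 7 and 8 form the side branch.

**Steps most likely to fail**

**Step 12.** The perpendicular ring B holds its C4' methoxy and C6' phenethyl groups over the two furan faces. The cycloaddition may therefore be slower than protodesilylation or thermal decay of the diene, or the reaction may stop after the first C–C bond.

The fallback forms the same two bonds one at a time at a lower oxidation level.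
- It sets out from 19. A vinylogous Mukaiyama–Michael addition to (E)-pent-3-en-2-one (TBSOTf cat., CH2Cl2, −78 °C, dilute acid work-up) should give the keto butenolide F1 as a diastereomer mixture whose centres are erased later.
- t-BuOK in THF should then drive a Dieckmann-type acylation of the ketone methylene by the lactone carbonyl. This gives the hydroxy diketone F2, held as its β-diketone enolate.
- MnO2 in CH2Cl2 should oxidise the allylic alcohol to the enedione F3, which enolises to the hydroquinone.
- The route is rejoined at 23, which is methylated as in step 13 without fluoride.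

**Step 10.** Attack of the tertiary phosphonate carbanion on a carbonyl group shielded by two ortho substituents may be sluggish. That would leave time for enolisation of the acyloxy ketone, acyl transfer or ester cleavage.

The fallback makes the C4–aryl bond of the butenolide by cross-coupling in place of the olefination.
- It sets out from 9. Aryllithium 11 is quenched with B(Oi-Pr)3 and worked up with acid to give the boronic acid F4.
- In parallel, tetronic acid is reductively alkylated with (2-methoxyphenyl)acetaldehyde and diethyl 2,6-dimethyl-1,4-dihydropyridine-3,5-dicarboxylate (L-proline cat., CH2Cl2) to give the 3-alkyltetronic acid F5.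
- Tf2O and i-Pr2NEt at −78 °C convert F5 into the enol triflate F6.
- Suzuki–Miyaura coupling of F4 with F6 (Pd(OAc)2, SPhos, K3PO4, PhMe/H2O, 80 °C) comes back to the route at 18.

**Step 14.** Addition of the peracid to a carbonyl group flanked by two ortho substituents may be slow, so that over-oxidation of the electron-rich, fully substituted rings competes.

The fallback excises the two-carbon unit through a benzylic hydroperoxide rearrangement.
- It sets out from 24. MeLi with CeCl3 (THF, −78 °C) should give the tertiary benzylic alcohol F7.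
- H2O2 with BF3·OEt2 (CH2Cl2, 0 °C) should convert F7 by way of the cumyl-type hydroperoxide F8. In a Hock rearrangement (aryl shift from carbon to oxygen) this gives the phenol F9.
- Ac2O and pyridine bring the material back to the route at 25.

**Further compounds**

F1 | step 12 | 3-[2-(2-methoxyphenyl)ethyl]-5-(4-oxopentan-2-yl)-4-ArB-furan-2(5H)-one (diastereomer mixture) | CC(=O)CC(C)C1OC(=O)C(CCc2ccccc2OC)=C1c1c(OC)c(C)c(OC)c(OC)c1CCc1ccccc1
F2 | step 12 | 6-acetyl-4-hydroxy-2-[2-(2-methoxyphenyl)ethyl]-5-methyl-3-ArB-cyclohex-2-en-1-one (diastereomer mixture) | CC(=O)C1C(C)C(O)C(c2c(OC)c(C)c(OC)c(OC)c2CCc2ccccc2)=C(CCc2ccccc2OC)C1=O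
F3 | step 12 | 5-acetyl-3-[2-(2-methoxyphenyl)ethyl]-6-methyl-2-ArB-cyclohex-2-ene-1,4-dione (diastereomer mixture) | CC(=O)C1C(C)C(=O)C(c2c(OC)c(C)c(OC)c(OC)c2CCc2ccccc2)=C(CCc2ccccc2OC)C1=O
F4 | step 10 | [2,4,5-trimethoxy-3-methyl-6-(2-phenylethyl)phenyl]boronic acid | COc1c(C)c(OC)c(B(O)O)c(CCc2ccccc2)c1OC
F5 | step 10 | 4-hydroxy-3-[2-(2-methoxyphenyl)ethyl]furan-2(5H)-one | COc1ccccc1CCC1=C(O)COC1=O
F6 | step 10 | 4-[2-(2-methoxyphenyl)ethyl]-5-oxo-2,5-dihydrofuran-3-yl trifluoromethanesulfonate | COc1ccccc1CCC1=C(OS(=O)(=O)C(F)(F)F)COC1=O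
F7 | step 14 | 2-{2,5-dimethoxy-3-[2-(2-methoxyphenyl)ethyl]-6-methyl-4-ArB-phenyl}propan-2-ol | CC(C)(O)c1c(C)c(OC)c(-c2c(OC)c(C)c(OC)c(OC)c2CCc2ccccc2)c(CCc2ccccc2OC)c1OC
F8 | step 14 | 2-{2,5-dimethoxy-3-[2-(2-methoxyphenyl)ethyl]-6-methyl-4-ArB-phenyl}propan-2-yl hydroperoxide | CC(C)(OO)c1c(C)c(OC)c(-c2c(OC)c(C)c(OC)c(OC)c2CCc2ccccc2)c(CCc2ccccc2OC)c1OC
F9 | step 14 | 2,5-dimethoxy-3-[2-(2-methoxyphenyl)ethyl]-6-methyl-4-ArB-phenol | Cc1c(O)c(OC)c(CCc2ccccc2OC)c(-c2c(OC)c(C)c(OC)c(OC)c2CCc2ccccc2)c1OC
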